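The cyclohexane ring is divided into two three-carbon units: C6–C7–C8, a methyl ketone enol, and C9–C10–C11, an allyl unit. A linalool-derived Z vinyl iodide and an allylic alcohol carrying a chiral sulfinyl group at C10 are first tied through a temporary C7–O–C9 ether. In the same flask a Claisen rearrangement forges the congested bond between the tertiary C6 and the quaternary C11, and the released methyl ketone closes C8–C9 by Michael addition to the new vinyl sulfoxide. The step exploits the 1,4-relation of the C7 oxygen and the C10 bromine across the ring: sulfur at C10 directs the facial course, activates C9 and is later exchanged for the equatorial bromide.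

Key step: step 6

Numbering used throughout: C1=C2 vinyl, C3 side-chain carbinol, C4, C5, ring C6 (CH), C7 (ring carbinol), C8, C9, C10 (CHBr), C11 (quaternary), C12–C15 the 4-methylpent-3-enyl ("homoprenyl") chain. The target is 3S,6S,7R,10S,11S.
Assumption: (S)-(+)-linalool (coriandrol) of high enantiomeric purity is taken as a purchasable terpene alcohol.

Step 1
Reactants: 1 (S)-(+)-linalool
Product: 2 (S)-linalool triethylsilyl ether
Conditions: Et3SiOTf, 2,6-lutidine, CH2Cl2, −78 to 0 °C
Reagents that add atoms: triethylsilyl trifluoromethanesulfonate, CC[Si](CC)(CC)OS(=O)(=O)C(F)(F)F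
Why: Silyl triflate with a hindered pyridine silylates the tertiary allylic alcohol without ionising it (silyl ether formation), and the ether prevents a ring-closing O-vinylation of this hydroxyl group in step 6, while C3 comes unchanged from the chiral pool.

Step 2
Reactants: 2 (S)-linalool triethylsilyl ether
Product: 3 (4S)-4-methyl-4-(triethylsilyloxy)hex-5-enal
Conditions: O3 (one equivalent), CH2Cl2/pyridine, −78 °C; then Me2S
Reagents that add atoms: ozone, [O-][O+]=O
Why: In this chemoselective ozonolysis the electron-rich trisubstituted alkene should react well before the vinyl group, which is deactivated and shielded by the adjacent silyloxy-bearing quaternary carbon, so that C6 is released as the aldehyde.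

Step 3
Reactants: 3 (4S)-4-methyl-4-(triethylsilyloxy)hex-5-enal
Product: 4 (3S,6Z)-7-iodo-3-methyl-3-(triethylsilyloxy)octa-1,6-diene
Conditions: EtPPh3I, n-BuLi, THF, 0 °C; I2, −78 °C; NaN(SiMe3)2, −20 °C; then 3, −78 °C
Reagents that add atoms: ethyltriphenylphosphonium iodide, CC[P+](c1ccccc1)(c1ccccc1)c1ccccc1.[I-]; iodine, II
Why: The Stork–Zhao-type Wittig reaction of the non-stabilised 1-iodoethylidene ylide adds C7 and C8 and should give the Z 2-iodoalkene under kinetic control, which fixes the enol ether geometry needed in step 6.

Step 4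
Reactants: 5 propargyl alcohol, 6 5-bromo-2-methylpent-2-ene
Product: 7 7-methyloct-6-en-2-yn-1-ol
Conditions: n-BuLi (two equivalents), THF/DMPU, −78 °C to rt
Reagents that add atoms: none
Why: The dilithiated propargyl alcohol is alkylated at the acetylide carbon by the primary bromide (SN2 acetylide alkylation), joining C9–C11 to the homoprenyl chain.

Step 5
Reactants: 7 7-methyloct-6-en-2-yn-1-ol
Product: 9 (2E)-3,7-dimethyl-2-[(S)-4-methylphenylsulfinyl]octa-2,6-dien-1-ol, via vinylmagnesium alkoxide 8 (not isolated)
Conditions: MeMgBr, Fe(acac)3 (cat.), THF, 0 °C to rt; then (1R,2S,5R)-menthyl (S)-4-methylbenzenesulfinate, −40 to 0 °C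
Reagents that add atoms: methylmagnesium bromide, C[Mg]Br; (1R,2S,5R)-menthyl (S)-4-methylbenzenesulfinate, C[C@@H]1CC[C@H]([C@@H](C1)O[S@](=O)c1ccc(C)cc1)C(C)C
Why: Alkoxide-directed iron-catalysed syn-carbomagnesiation puts the methyl group on the distal alkyne carbon C11 and magnesium on C10, so that the homoprenyl chain is cis to C9, and Andersen-type substitution at sulfur with inversion then installs the sulfinyl stereocentre with retention of the alkene geometry.

Step 6
Reactants: 4 (3S,6Z)-7-iodo-3-methyl-3-(triethylsilyloxy)octa-1,6-diene, 9 (2E)-3,7-dimethyl-2-[(S)-4-methylphenylsulfinyl]octa-2,6-dien-1-ol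
Product: 12 (2S,3S,4S)-3-methyl-3-(4-methylpent-3-enyl)-2-[(3S)-3-methyl-3-(triethylsilyloxy)pent-4-enyl]-4-[(R)-4-methylphenylsulfinyl]cyclohexanone, via allyl vinyl ether 10 (not isolated), via methyl ketone 11 (not isolated)
Conditions: CuI (cat.), 3,4,7,8-tetramethyl-1,10-phenanthroline (cat.), Cs2CO3, toluene, 110 °C; then THF, KOt-Bu (cat.), t-BuOH, −20 °C
Reagents that add atoms: none
Why: Copper-catalysed Ullmann-type O-vinylation joins 4 and 9 with retention of the Z geometry to give allyl vinyl ether 10, which rearranges at the same temperature by a [3,3]-sigmatropic Claisen shift to methyl ketone 11, forming C6–C11 and cleaving the temporary O–C9 bond, the closest known type being the domino copper-catalysed C–O coupling/Claisen rearrangement of vinyl iodides with allylic alcohols. After cooling, catalytic KOt-Bu enolises the unhindered methyl group C8, which adds to the CH2 terminus C9 of the vinyl sulfoxide (Michael addition of a ketone enolate to a vinyl sulfoxide) and closes the only ring in a 6-endo-trig mode. The relative configuration of C6 and C11 follows from the chair transition state, in which the Z enol ether places the side chain and the alkene geometry of 9 places the homoprenyl chain in anti axial positions, so that the side chain ends cis to the C11 methyl group. The absolute sense is set by sulfur: allylic 1,3-strain with the cis methyl group holds the sulfur lone pair in the alkene plane, the p-tolyl group shields one face, and C6 bonds to C11 on the face that carries the sulfinyl oxygen, as in known Claisen rearrangements of allyl vinyl ethers bearing a sulfinyl group at position 5. C10 arises by protonation and its configuration is of no consequence because it becomes a ketone in step 9 (the equatorial epimer is drawn). The step needs enolisation at C8 rather than C6 and no epimerisation at C6, which is secured because attack from C6 would give a four-membered ring, C6–H is shielded by the quaternary C11, the base is catalytic, cold and buffered by t-BuOH, and the cold second stage also keeps the new alkyl sulfoxide from syn elimination.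

Step 7
Reactants: 12 ring ketone sulfoxide
Product: 13 (1R,2S,3S,4S)-1,3-dimethyl-3-(4-methylpent-3-enyl)-2-[(3S)-3-methyl-3-(triethylsilyloxy)pent-4-enyl]-4-[(R)-4-methylphenylsulfinyl]cyclohexanol
Conditions: MeLi, CeCl3, THF, −78 °C
Reagents that add atoms: methyllithium, [Li]C
Why: The weakly basic organocerium reagent adds 1,2 to the enolisable ketone, and because the axial C11 methyl group blocks axial attack in the chair with the equatorial side chain (the flipped chair is blocked on both faces), the methyl group should enter equatorially and set C7 with the axial hydroxyl group.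

Step 8
Reactants: 13 tertiary alcohol sulfoxide
Product: 14 bis(triethylsilyl) ether of 13
Conditions: Et3SiOTf, 2,6-lutidine, CH2Cl2, 0 °C to rt
Reagents that add atoms: triethylsilyl trifluoromethanesulfonate, CC[Si](CC)(CC)OS(=O)(=O)C(F)(F)F
Why: Silylation of the hindered tertiary C7 hydroxyl group (silyl ether formation) prevents its transannular attack on C10, which could otherwise form a 1,4-oxygen bridge in steps 9 and 11.

Step 9
Reactants: 14 bis(triethylsilyl) ether sulfoxide
Product: 16 (2S,3S,4R)-2,4-dimethyl-2-(4-methylpent-3-enyl)-3-[(3S)-3-methyl-3-(triethylsilyloxy)pent-4-enyl]-4-(triethylsilyloxy)cyclohexanone, via trifluoroacetoxy sulfide 15 (not isolated)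
Conditions: (CF3CO)2O, 2,6-lutidine, CH2Cl2, 0 °C; then H2O, rt
Reagents that add atoms: trifluoroacetic anhydride, O=C(OC(=O)C(F)(F)F)C(F)(F)F
Why: In the Pummerer reaction the acylated sulfoxide can lose only the single alpha hydrogen at C10, and hydrolysis of the resulting O,S-acetal ester releases the C10 ketone and removes the spent auxiliary under buffered conditions that spare the silyl ethers and alkenes.

Step 10
Reactants: 16 C10 ketone
Product: 17 (1R,2S,3S,4R)-2,4-dimethyl-2-(4-methylpent-3-enyl)-3-[(3S)-3-methyl-3-(triethylsilyloxy)pent-4-enyl]-4-(triethylsilyloxy)cyclohexanol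
Conditions: Li(s-Bu)3BH, THF, −78 to 0 °C; then aq. NaOH, H2O2
Reagents that add atoms: none
Why: With the ring now locked by the equatorial side chain, C7 methyl group and homoprenyl chain, the bulky trialkylborohydride should attack the alpha-quaternary ketone from the equatorial side, as it does with 4,4-dimethyl-3-keto terpenoids, and give the axial C10 alcohol.

Step 11
Reactants: 17 axial C10 alcohol
Product: 18 bis(triethylsilyl) ether of the target
Conditions: CBr4, PPh3, toluene, 0 to 60 °C
Reagents that add atoms: tetrabromomethane, BrC(Br)(Br)Br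
Why: The Appel reaction activates only the secondary hydroxyl group, and bromide displaces the axial oxyphosphonium group by SN2 with inversion, which sets the equatorial C10 bromide cis to the C11 methyl group.

Step 12
Reactants: 18 bis(triethylsilyl) ether of the target
Product: 19 target (3S,6S,7R,10S,11S)
Conditions: HF·pyridine, pyridine, THF, 0 °C to rt
Reagents that add atoms: none
Why: Buffered fluoride-mediated desilylation cleaves both tertiary silyl ethers without ionising the tertiary allylic alcohol or eliminating the equatorial bromide.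

Compound list
1 | (S)-(+)-linalool | C=C[C@@](C)(O)CCC=C(C)C | starting material
2 | (S)-linalool triethylsilyl ether | C=C[C@@](C)(O[Si](CC)(CC)CC)CCC=C(C)C | intermediate
3 | (4S)-4-methyl-4-(triethylsilyloxy)hex-5-enal | C=C[C@@](C)(O[Si](CC)(CC)CC)CCC=O | intermediate
4 | (3S,6Z)-7-iodo-3-methyl-3-(triethylsilyloxy)octa-1,6-diene | C=C[C@@](C)(O[Si](CC)(CC)CC)CC/C=C(/C)I | intermediate
5 | propargyl alcohol | C#CCO | starting material
6 | 5-bromo-2-methylpent-2-ene | CC(C)=CCCBr | starting material
7 | 7-methyloct-6-en-2-yn-1-ol | OCC#CCCC=C(C)C | intermediate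
8 | bromomagnesium alkoxide of (2E)-2-(bromomagnesio)-3,7-dimethylocta-2,6-dien-1-ol | CC(C)=CCC/C(C)=C(\CO[Mg]Br)[Mg]Br | intermediate
9 | (2E)-3,7-dimethyl-2-[(S)-4-methylphenylsulfinyl]octa-2,6-dien-1-ol | CC(C)=CCC/C(C)=C(\CO)[S@@](=O)c1ccc(C)cc1 | intermediate
10 | allyl vinyl ether from 4 and 9 (Z enol ether, sulfur S) | C=C[C@@](C)(O[Si](CC)(CC)CC)CC/C=C(/C)OC/C(=C(/C)CCC=C(C)C)[S@@](=O)c1ccc(C)cc1 | intermediate
11 | acyclic methyl ketone (6S,11S) with the 1-sulfinylvinyl group on C11 | C=C[C@@](C)(O[Si](CC)(CC)CC)CC[C@H](C(C)=O)[C@](C)(CCC=C(C)C)C(=C)[S@@](=O)c1ccc(C)cc1 | intermediate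
12 | ring ketone with the C10 sulfoxide (6S,10S,11S; sulfur R by CIP, unchanged in space) | C=C[C@@](C)(O[Si](CC)(CC)CC)CC[C@H]1[C@](C)(CCC=C(C)C)[C@@H]([S@@](=O)c2ccc(C)cc2)CCC1=O | intermediate
13 | tertiary C7 alcohol (7R) with the C10 sulfoxide | C=C[C@@](C)(O[Si](CC)(CC)CC)CC[C@H]1[C@](C)(CCC=C(C)C)[C@@H]([S@@](=O)c2ccc(C)cc2)CC[C@@]1(C)O | intermediate
14 | bis(triethylsilyl) ether of 13 | C=C[C@@](C)(O[Si](CC)(CC)CC)CC[C@H]1[C@](C)(CCC=C(C)C)[C@@H]([S@@](=O)c2ccc(C)cc2)CC[C@@]1(C)O[Si](CC)(CC)CC | intermediate
15 | C10 trifluoroacetoxy p-tolyl sulfide | C=C[C@@](C)(O[Si](CC)(CC)CC)CC[C@H]1[C@](C)(CCC=C(C)C)C(OC(=O)C(F)(F)F)(Sc2ccc(C)cc2)CC[C@@]1(C)O[Si](CC)(CC)CC | intermediate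
16 | C10 ketone, bis(triethylsilyl) ether | C=C[C@@](C)(O[Si](CC)(CC)CC)CC[C@H]1[C@](C)(CCC=C(C)C)C(=O)CC[C@@]1(C)O[Si](CC)(CC)CC | intermediate
17 | axial C10 alcohol (10R), bis(triethylsilyl) ether | C=C[C@@](C)(O[Si](CC)(CC)CC)CC[C@H]1[C@](C)(CCC=C(C)C)[C@H](O)CC[C@@]1(C)O[Si](CC)(CC)CC | intermediate
18 | equatorial C10 bromide (10S), bis(triethylsilyl) ether | C=C[C@@](C)(O[Si](CC)(CC)CC)CC[C@H]1[C@](C)(CCC=C(C)C)[C@@H](Br)CC[C@@]1(C)O[Si](CC)(CC)CC | intermediate
19 | CNP0237376.1 | C=C[C@@](C)(O)CC[C@H]1[C@](C)(CCC=C(C)C)[C@@H](Br)CC[C@@]1(C)O | target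

Total step count: 12. Longest linear sequence: 10 (steps 1–3 and 6–12).

Steps most likely to fail

Step 6. The C–O coupling of the alpha-branched vinyl iodide with the hindered alcohol may be slow or stopped by binding of the sulfoxide to copper, and the doubly axial chair may lose out to a boat, which would erode the C6/C11 relation.

Step 11. Substitution at the neopentyl secondary centre may be overtaken by elimination towards C9 or by migration of the antiperiplanar C11 methyl group. The fallback sets out from 16 and replaces substitution by a radical hydrogen delivery.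
- 1,2-Bis(tert-butyldimethylsilyl)hydrazine with catalytic Sc(OTf)3 gives the N-silyl hydrazone F1.
- CuBr2 and Et3N in methanol convert F1 into the C10 geminal dibromide F2.
- One equivalent of Bu3SnH with catalytic (PhSe)2 and Et3B/air removes one bromine.

In the locked chair the alpha-bromo radical should take hydrogen on the axial face away from the axial C11 methyl group. The fast donor PhSeH should forestall cyclisation onto the homoprenyl alkene. The route is rejoined at 18.

Step 5. The carbomagnesiation may go with the wrong regiochemistry or stall, and surplus MeMgBr may consume the sulfinate. The fallback sets out from 6 and builds the alkene on sulfur.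
- 1-Propynylmagnesium bromide and the same menthyl sulfinate give (S)-1-propynyl p-tolyl sulfoxide F3.
- The Grignard reagent of 6 with CuBr·SMe2 adds syn across the alkyne (carbocupration of an alkynyl sulfoxide) to give, after protonation, (R)-[(1E)-2,6-dimethylhepta-1,5-dienyl] p-tolyl sulfoxide F4.
- Alpha-lithiation of F4 with LiN(i-Pr)2 and trapping with formaldehyde rejoins the route at 9.

Further compounds
F1 | step 11 | N-tert-butyldimethylsilyl hydrazone of 16 | C=C[C@@](C)(O[Si](CC)(CC)CC)CC[C@H]1[C@](C)(CCC=C(C)C)C(=NN[Si](C)(C)C(C)(C)C)CC[C@@]1(C)O[Si](CC)(CC)CC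
F2 | step 11 | C10 geminal dibromide, bis(triethylsilyl) ether | C=C[C@@](C)(O[Si](CC)(CC)CC)CC[C@H]1[C@](C)(CCC=C(C)C)C(Br)(Br)CC[C@@]1(C)O[Si](CC)(CC)CC
F3 | step 5 | (S)-1-propynyl p-tolyl sulfoxide | CC#C[S@@](=O)c1ccc(C)cc1
F4 | step 5 | (R)-[(1E)-2,6-dimethylhepta-1,5-dienyl] p-tolyl sulfoxide | CC(C)=CCC/C(C)=C/[S@@](=O)c1ccc(C)cc1
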